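## Retrosynthetic overview

1. The C15–O ester is made last, by Mitsunobu union of the macrocyclic primary allylic alcohol with silyl-protected (Z)-2-(hydroxymethyl)but-2-enoic acid.
2. The ten-membered ring is formed second, at C6–C7, by intramolecular chromium Barbier allylation of a 3-(bromomethyl)butenolide onto a (Z)-enal; C8 relays to C7 and C6.
3. The butenolide ring is formed first, by ring-closing metathesis of an (S)-allylic 2-(bromomethyl)acrylate. Its C8–O bond is the key step: a new enantioselective Pd-catalysed branched allylic C–H acyloxylation of a terminal alkene.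
4. The acyclic triene comes from B-alkyl Suzuki coupling of a (Z)-iodoalkene (from 2-butyne-1,4-diol; fixes ring-cis C4=C5 and C15–O) with a homoallylic iodide (from hex-1-en-5-yne; fixes (E)-C1=C10).

Assumption: positions use germacrane numbering (C8 lactone carbinol, C7 fusion carbon bearing C11, C6 carbinol, C4 bearing C15H2O, C10 bearing the C14 methyl), the target is (6R,7S,8S), and hex-1-en-5-yne and 2-(bromomethyl)acrylic acid are taken as catalogue reagents.

## Route

Step 1
Reactants: 1 2-butyne-1,4-diol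
Product: 2 4-[(tert-butyldimethylsilyl)oxy]but-2-yn-1-ol
Conditions: TBSCl (1 equiv), imidazole, 1 (4 equiv), THF, 0 °C to rt
Reagents that add atoms: tert-butyldimethylsilyl chloride CC(C)(C)[Si](C)(C)Cl
Why: Silyl ether formation on a symmetrical diol used in excess gives essentially only the mono-ether; no stereocentre is involved.

Step 2
Reactants: 2 4-[(tert-butyldimethylsilyl)oxy]but-2-yn-1-ol
Product: 4 (Z)-4-[(tert-butyldimethylsilyl)oxy]-3-iodobut-2-en-1-ol, via sodium alkenylaluminate 3 (not isolated)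
Conditions: NaAlH2(OCH2CH2OCH3)2, THF, 0 °C; EtOAc quench; then I2, −78 °C to 0 °C
Reagents that add atoms: iodine II
Why: Hydroxyl-directed trans-hydroalumination puts hydride on the carbon next to the free carbinol and aluminium on the distal carbon in a five-membered aluminate (kept at or below 0 °C so that silanolate is not lost), and iodinolysis with retention gives the iodoalkene with iodine cis to the CH2OH carbon, which fixes the ring-cis C4=C5 geometry.

Step 3
Reactants: 5 hex-1-en-5-yne
Product: 8 (E)-4-methylocta-3,7-dien-1-ol, via alkenylalane 6 (not isolated), via lithium alanate 7 (not isolated)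
Conditions: Me3Al, Cp2ZrCl2 (20 mol %), CH2Cl2, 0 °C to rt; then n-BuLi, THF, −78 °C; then oxirane, −78 °C to rt
Reagents that add atoms: trimethylaluminium C[Al](C)C; oxirane C1CO1
Why: Zirconium-catalysed syn-carboalumination (Negishi) of the terminal alkyne puts methyl on the internal carbon and aluminium on the terminus, and the derived alanate opens oxirane with retention, which sets the (E)-C1=C10 olefin.

Step 4
Reactants: 8 (E)-4-methylocta-3,7-dien-1-ol
Product: 9 (E)-8-iodo-5-methylocta-1,5-diene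
Conditions: I2, PPh3, imidazole, CH2Cl2, 0 °C
Reagents that add atoms: iodine II
Why: Appel iodination of a primary alcohol is neutral and leaves both olefins untouched.

Step 5
Reactants: 9 (E)-8-iodo-5-methylocta-1,5-diene; 4 (Z)-4-[(tert-butyldimethylsilyl)oxy]-3-iodobut-2-en-1-ol
Product: 12 (2E,6E)-3-{[(tert-butyldimethylsilyl)oxy]methyl}-7-methylundeca-2,6,10-trien-1-ol, via alkyllithium 10 (not isolated), via lithium borinate 11 (not isolated)
Conditions: t-BuLi (2.1 equiv), Et2O, −78 °C; B-methoxy-9-BBN, THF, −78 °C to rt; then 4, Pd(dppf)Cl2 (5 mol %), AsPh3, Cs2CO3, DMF/H2O, rt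
Reagents that add atoms: none
Why: Iodine–lithium exchange and trapping with B-methoxy-9-BBN give a borinate that couples with the alkenyl iodide with retention of geometry (B-alkyl Suzuki–Miyaura coupling) and tolerates the free allylic alcohol, so the C3 chain ends up cis to C6.

Step 6
Reactants: 12 (2E,6E)-3-{[(tert-butyldimethylsilyl)oxy]methyl}-7-methylundeca-2,6,10-trien-1-ol; 13 2-(bromomethyl)acrylic acid
Product: 14 (3S,5E,9E)-9-{[(tert-butyldimethylsilyl)oxy]methyl}-11-hydroxy-5-methylundeca-1,5,9-trien-3-yl 2-(bromomethyl)prop-2-enoate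
Conditions: Pd(OAc)2 (10 mol %), chiral sulfoxide–oxazoline ligand 4-tert-butyl-2-[2-(p-tolylsulfinyl)phenyl]-4,5-dihydrooxazole (12 mol %; the like diastereomer, as whichever enantiomer delivers 14), 13 (2 equiv), 1,4-benzoquinone (2 equiv), 4 Å MS, 1,4-dioxane, 45 °C
Reagents that add atoms: none
Why: Proposed new method: enantioselective branched allylic C–H acyloxylation, in which the sulfoxide-ligated divalent palladium carboxylate cleaves a C8–H bond of the terminal alkene only (trisubstituted alkenes are not engaged) to give a π-allylpalladium carboxylate that still carries the chiral S,N-ligand, benzoquinone binding then triggers inner-sphere C–O reductive elimination at the internal allyl terminus, and because the π-allyl faces interconvert by π–σ–π shifts faster than C–O formation the ligand pocket decides the C8 configuration (8S with the matched ligand antipode, to be fixed by screening); the closest known reaction types are the racemic Pd(OAc)2/bis-sulfoxide/benzoquinone branched allylic C–H esterification of terminal olefins with carboxylic acids and enantioselective intramolecular allylic C–H oxidation with Pd/chiral sulfoxide–oxazoline catalysts.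

Step 7
Reactants: 14 (3S,5E,9E)-9-{[(tert-butyldimethylsilyl)oxy]methyl}-11-hydroxy-5-methylundeca-1,5,9-trien-3-yl 2-(bromomethyl)prop-2-enoate
Product: 15 (5S)-3-(bromomethyl)-5-[(2E,6E)-6-{[(tert-butyldimethylsilyl)oxy]methyl}-8-hydroxy-2-methylocta-2,6-dien-1-yl]furan-2(5H)-one
Conditions: second-generation Grubbs catalyst (H2IMes)(PCy3)Cl2Ru=CHPh (5 mol %), CH2Cl2, 40 °C
Reagents that add atoms: none
Why: Ring-closing metathesis between the terminal vinyl group and the 1,1-disubstituted acrylate closes the butenolide with loss of ethene, while the trisubstituted olefins are inert and the C8 stereocentre is untouched.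

Step 8
Reactants: 15 (5S)-3-(bromomethyl)-5-[(2E,6E)-6-{[(tert-butyldimethylsilyl)oxy]methyl}-8-hydroxy-2-methylocta-2,6-dien-1-yl]furan-2(5H)-one
Product: 16 (2E,6E)-8-[(2S)-4-(bromomethyl)-5-oxo-2,5-dihydrofuran-2-yl]-3-{[(tert-butyldimethylsilyl)oxy]methyl}-7-methylocta-2,6-dienal
Conditions: MnO2 (15 equiv), CH2Cl2, 0 °C to rt
Reagents that add atoms: none
Why: MnO2 oxidises only the primary allylic alcohol to the enal under neutral conditions (allylic oxidation), which keeps the olefin geometry and does not enolise the butenolide, so the sensitive (Z)-type enal is made only just before ring closure.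

Step 9
Reactants: 16 (2E,6E)-8-[(2S)-4-(bromomethyl)-5-oxo-2,5-dihydrofuran-2-yl]-3-{[(tert-butyldimethylsilyl)oxy]methyl}-7-methylocta-2,6-dienal
Product: 17 (3aS,4R,5E,9E,11aS)-6-{[(tert-butyldimethylsilyl)oxy]methyl}-4-hydroxy-10-methyl-3-methylidene-3a,4,7,8,11,11a-hexahydrocyclodeca[b]furan-2(3H)-one
Conditions: CrCl2 (6 equiv), THF, rt, slow addition of 16 (final 3 mM); aq. NH4Cl
Reagents that add atoms: none
Why: In this intramolecular Nozaki–Hiyama-type chromium Barbier allylation the allylchromium from the bromomethylbutenolide adds through C7 in a chair Zimmerman–Traxler transition state, anti to the C8 substituent (trans-lactone, 7S) and with the enal substituent equatorial (anti C6/C7, 6R), which regenerates the exocyclic methylene and closes the ten-membered ring.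

Step 10
Reactants: 17 (3aS,4R,5E,9E,11aS)-6-{[(tert-butyldimethylsilyl)oxy]methyl}-4-hydroxy-10-methyl-3-methylidene-3a,4,7,8,11,11a-hexahydrocyclodeca[b]furan-2(3H)-one
Product: 18 (3aS,4R,5E,9E,11aS)-4-hydroxy-6-(hydroxymethyl)-10-methyl-3-methylidene-3a,4,7,8,11,11a-hexahydrocyclodeca[b]furan-2(3H)-one
Conditions: HF·pyridine, pyridine, THF, 0 °C
Reagents that add atoms: none
Why: Buffered fluoride desilylation removes the primary allylic TBS ether without base, so the α-methylene lactone and the stereocentres are not disturbed.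

Step 11
Reactants: 19 but-2-yn-1-ol
Product: 20 (Z)-2-(tributylstannyl)but-2-en-1-ol
Conditions: Bu3SnH (1.1 equiv), [Cp*RuCl]4 (1.5 mol %), CH2Cl2, rt
Reagents that add atoms: tributylstannane CCCC[SnH](CCCC)CCCC
Why: Hydroxyl-directed ruthenium-catalysed trans-hydrostannation places tin on the alkyne carbon next to the carbinol and hydrogen trans to it, so tin is cis to the methyl group.

Step 12
Reactants: 20 (Z)-2-(tributylstannyl)but-2-en-1-ol
Product: 21 tert-butyldimethyl{[(Z)-2-(tributylstannyl)but-2-en-1-yl]oxy}silane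
Conditions: TBSCl, imidazole, DMF, rt
Reagents that add atoms: tert-butyldimethylsilyl chloride CC(C)(C)[Si](C)(C)Cl
Why: Standard silyl ether formation protects the hydroxyl for the lithiation and for the final esterification.

Step 13
Reactants: 21 tert-butyldimethyl{[(Z)-2-(tributylstannyl)but-2-en-1-yl]oxy}silane
Product: 23 (Z)-2-{[(tert-butyldimethylsilyl)oxy]methyl}but-2-enoic acid, via alkenyllithium 22 (not isolated)
Conditions: n-BuLi, THF, −78 °C; then CO2, −78 °C to rt; dilute HCl to pH 3
Reagents that add atoms: carbon dioxide O=C=O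
Why: Tin–lithium exchange and carboxylation both go with retention of olefin geometry, giving the acid with methyl cis to the carboxyl group.

Step 14
Reactants: 18 (3aS,4R,5E,9E,11aS)-4-hydroxy-6-(hydroxymethyl)-10-methyl-3-methylidene-3a,4,7,8,11,11a-hexahydrocyclodeca[b]furan-2(3H)-one; 23 (Z)-2-{[(tert-butyldimethylsilyl)oxy]methyl}but-2-enoic acid
Product: 25 [(3aS,4R,5E,9E,11aS)-4-hydroxy-10-methyl-3-methylidene-2-oxo-2,3,3a,4,7,8,11,11a-octahydrocyclodeca[b]furan-6-yl]methyl (2Z)-2-(hydroxymethyl)but-2-enoate, via silyl ether 24 (not isolated)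
Conditions: PPh3, DIAD, THF, 0 °C; then HF·pyridine, 0 °C
Reagents that add atoms: none
Why: Mitsunobu esterification activates the less hindered primary allylic C15–OH and the carboxylate displaces it by SN2, which leaves the acid's Z geometry and the secondary C6–OH alone, and HF·pyridine then removes the silyl group.

## Compound list

1 | 2-butyne-1,4-diol | OCC#CCO | starting material
2 | 4-[(tert-butyldimethylsilyl)oxy]but-2-yn-1-ol | OCC#CCO[Si](C)(C)C(C)(C)C | intermediate
3 | sodium 2,2-bis(2-methoxyethoxy)-3-{[(tert-butyldimethylsilyl)oxy]methyl}-2,5-dihydro-1,2-oxaaluminol-2-uide (cyclic alkenylaluminate) | [Na+].COCCO[Al-]1(OCCOC)OCC=C1CO[Si](C)(C)C(C)(C)C | intermediate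
4 | (Z)-4-[(tert-butyldimethylsilyl)oxy]-3-iodobut-2-en-1-ol | OC/C=C(\I)CO[Si](C)(C)C(C)(C)C | intermediate
5 | hex-1-en-5-yne | C=CCCC#C | starting material
6 | dimethyl[(E)-2-methylhexa-1,5-dien-1-yl]alane | C[Al](C)/C=C(\C)CCC=C | intermediate
7 | lithium butyl(dimethyl)[(E)-2-methylhexa-1,5-dien-1-yl]alanate | [Li+].CCCC[Al-](C)(C)/C=C(\C)CCC=C | intermediate
8 | (E)-4-methylocta-3,7-dien-1-ol | OCC/C=C(\C)CCC=C | intermediate
9 | (E)-8-iodo-5-methylocta-1,5-diene | ICC/C=C(\C)CCC=C | intermediate
10 | [(E)-4-methylocta-3,7-dien-1-yl]lithium | [Li]CC/C=C(\C)CCC=C | intermediate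
11 | lithium 9-methoxy-9-[(E)-4-methylocta-3,7-dien-1-yl]-9-boranuidabicyclo[3.3.1]nonane | [Li+].CO[B-]1(CC/C=C(\C)CCC=C)C2CCCC1CCC2 | intermediate
12 | (2E,6E)-3-{[(tert-butyldimethylsilyl)oxy]methyl}-7-methylundeca-2,6,10-trien-1-ol (C4 chain cis to C1) | OC/C=C(/CO[Si](C)(C)C(C)(C)C)CC/C=C(\C)CCC=C | intermediate
13 | 2-(bromomethyl)acrylic acid | C=C(CBr)C(=O)O | starting material
14 | (3S,5E,9E)-9-{[(tert-butyldimethylsilyl)oxy]methyl}-11-hydroxy-5-methylundeca-1,5,9-trien-3-yl 2-(bromomethyl)prop-2-enoate | C=C(CBr)C(=O)O[C@H](C=C)C/C(C)=C/CC/C(CO[Si](C)(C)C(C)(C)C)=C\CO | intermediate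
15 | (5S)-3-(bromomethyl)-5-[(2E,6E)-6-{[(tert-butyldimethylsilyl)oxy]methyl}-8-hydroxy-2-methylocta-2,6-dien-1-yl]furan-2(5H)-one | O=C1O[C@@H](C/C(C)=C/CC/C(CO[Si](C)(C)C(C)(C)C)=C\CO)C=C1CBr | intermediate
16 | (2E,6E)-8-[(2S)-4-(bromomethyl)-5-oxo-2,5-dihydrofuran-2-yl]-3-{[(tert-butyldimethylsilyl)oxy]methyl}-7-methylocta-2,6-dienal | O=C1O[C@@H](C/C(C)=C/CC/C(CO[Si](C)(C)C(C)(C)C)=C\C=O)C=C1CBr | intermediate
17 | (3aS,4R,5E,9E,11aS)-6-{[(tert-butyldimethylsilyl)oxy]methyl}-4-hydroxy-10-methyl-3-methylidene-3a,4,7,8,11,11a-hexahydrocyclodeca[b]furan-2(3H)-one | C=C1C(=O)O[C@H]2C/C(C)=C/CC/C(CO[Si](C)(C)C(C)(C)C)=C\[C@@H](O)[C@H]12 | intermediate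
18 | (3aS,4R,5E,9E,11aS)-4-hydroxy-6-(hydroxymethyl)-10-methyl-3-methylidene-3a,4,7,8,11,11a-hexahydrocyclodeca[b]furan-2(3H)-one | C=C1C(=O)O[C@H]2C/C(C)=C/CC/C(CO)=C\[C@@H](O)[C@H]12 | intermediate
19 | but-2-yn-1-ol | CC#CCO | starting material
20 | (Z)-2-(tributylstannyl)but-2-en-1-ol | C/C=C(/CO)[Sn](CCCC)(CCCC)CCCC | intermediate
21 | tert-butyldimethyl{[(Z)-2-(tributylstannyl)but-2-en-1-yl]oxy}silane | C/C=C(/CO[Si](C)(C)C(C)(C)C)[Sn](CCCC)(CCCC)CCCC | intermediate
22 | (1-{[(tert-butyldimethylsilyl)oxy]methyl}prop-1-en-1-yl)lithium, lithium cis to methyl | C/C=C(/CO[Si](C)(C)C(C)(C)C)[Li] | intermediate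
23 | (Z)-2-{[(tert-butyldimethylsilyl)oxy]methyl}but-2-enoic acid | C/C=C(/CO[Si](C)(C)C(C)(C)C)C(=O)O | intermediate
24 | [(3aS,4R,5E,9E,11aS)-4-hydroxy-10-methyl-3-methylidene-2-oxo-2,3,3a,4,7,8,11,11a-octahydrocyclodeca[b]furan-6-yl]methyl (2Z)-2-{[(tert-butyldimethylsilyl)oxy]methyl}but-2-enoate | C=C1C(=O)O[C@H]2C/C(C)=C/CC/C(COC(=O)/C(=C\C)CO[Si](C)(C)C(C)(C)C)=C\[C@@H](O)[C@H]12 | intermediate
25 | [(3aS,4R,5E,9E,11aS)-4-hydroxy-10-methyl-3-methylidene-2-oxo-2,3,3a,4,7,8,11,11a-octahydrocyclodeca[b]furan-6-yl]methyl (2Z)-2-(hydroxymethyl)but-2-enoate | C=C1C(=O)O[C@H]2C/C(C)=C/CC/C(COC(=O)/C(=C\C)CO)=C\[C@@H](O)[C@H]12 | target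

## Step count and risks

Total step count: 14. Longest linear sequence: 9 (steps 1, 2, 5, 6, 7, 8, 9, 10, 14).

The three steps most likely to fail are steps 6, 9 and 14.

**Step 6 (the proposed new allylic C–H acyloxylation).** The enantioselectivity, the tolerance of the free allylic alcohol and the stability of the allylic bromide acid under the oxidative conditions are all untested. The fallback uses known chemistry only; it sets out from 12 and comes back at 16. 12 is first oxidised with MnO2 to (2E,6E)-3-{[(tert-butyldimethylsilyl)oxy]methyl}-7-methylundeca-2,6,10-trienal F1, so that no second hydroxyl competes later. Racemic branched allylic C–H acetoxylation (Pd(OAc)2, 1,2-bis(phenylsulfinyl)ethane, benzoquinone, AcOH, dioxane, 43 °C) gives rac-(5E,9E)-9-{[(tert-butyldimethylsilyl)oxy]methyl}-5-methyl-11-oxoundeca-1,5,9-trien-3-yl acetate F2. Lipase-catalysed hydrolysis (Candida antarctica lipase B, pH 7 buffer) releases the fast-reacting enantiomer as (2E,6E,9S)-3-{[(tert-butyldimethylsilyl)oxy]methyl}-9-hydroxy-7-methylundeca-2,6,10-trienal F3 (at most 50 %; the (R)-acetate stays behind). Steglich esterification with 13 (DCC, 5 mol % DMAP, CH2Cl2, 0 °C) gives (3S,5E,9E)-9-{[(tert-butyldimethylsilyl)oxy]methyl}-5-methyl-11-oxoundeca-1,5,9-trien-3-yl 2-(bromomethyl)prop-2-enoate F4. Ring-closing metathesis under the conditions of step 7 returns 16. The cost is that the sensitive enal is carried through two warm, weakly acidic steps.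

**Step 9 (ten-membered ring closure).** It may give oligomers or the wrong C6/C7 diastereomer. The fallback installs the nucleophile before the electrophile is unveiled; it sets out from 15 and comes back at 17. Palladium-catalysed Miyaura-type allylic borylation (B2pin2, Pd2(dba)3, toluene, 50 °C) converts the bromide into (5S)-5-[(2E,6E)-6-{[(tert-butyldimethylsilyl)oxy]methyl}-8-hydroxy-2-methylocta-2,6-dien-1-yl]-3-[(4,4,5,5-tetramethyl-1,3,2-dioxaborolan-2-yl)methyl]furan-2(5H)-one F5. Dess–Martin oxidation of its C6 alcohol in dilute solution gives (2E,6E)-3-{[(tert-butyldimethylsilyl)oxy]methyl}-7-methyl-8-{(2S)-5-oxo-4-[(4,4,5,5-tetramethyl-1,3,2-dioxaborolan-2-yl)methyl]-2,5-dihydrofuran-2-yl}octa-2,6-dienal F6. F6 closes the ring by intramolecular allylboration through a closed six-membered transition state with the same anti/trans topicity (40–60 °C, or catalytic Sc(OTf)3). Aqueous work-up of the borate gives 17.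

**Step 14 (site-selective Mitsunobu esterification).** It may suffer from SN2′ attack, reaction at the C6–OH, or phosphine addition to the α-methylene lactone. The fallback activates the acid instead of the alcohol; it sets out from 23 and comes back at 24. 23 is treated with 2,4,6-trichlorobenzoyl chloride and Et3N in toluene to give (2Z)-2-{[(tert-butyldimethylsilyl)oxy]methyl}but-2-enoic 2,4,6-trichlorobenzoic anhydride F7. F7 acylates the primary C15–OH of 18 in toluene at rt to 40 °C without a nucleophilic catalyst, conditions that keep the angelate-type Z geometry, and gives 24. HF·pyridine as in step 14 then gives 25.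

## Further compounds

F1 | step 6 | (2E,6E)-3-{[(tert-butyldimethylsilyl)oxy]methyl}-7-methylundeca-2,6,10-trienal | O=C/C=C(/CO[Si](C)(C)C(C)(C)C)CC/C=C(\C)CCC=C
F2 | step 6 | rac-(5E,9E)-9-{[(tert-butyldimethylsilyl)oxy]methyl}-5-methyl-11-oxoundeca-1,5,9-trien-3-yl acetate | CC(=O)OC(C=C)C/C(C)=C/CC/C(CO[Si](C)(C)C(C)(C)C)=C\C=O
F3 | step 6 | (2E,6E,9S)-3-{[(tert-butyldimethylsilyl)oxy]methyl}-9-hydroxy-7-methylundeca-2,6,10-trienal | O[C@H](C=C)C/C(C)=C/CC/C(CO[Si](C)(C)C(C)(C)C)=C\C=O
F4 | step 6 | (3S,5E,9E)-9-{[(tert-butyldimethylsilyl)oxy]methyl}-5-methyl-11-oxoundeca-1,5,9-trien-3-yl 2-(bromomethyl)prop-2-enoate | C=C(CBr)C(=O)O[C@H](C=C)C/C(C)=C/CC/C(CO[Si](C)(C)C(C)(C)C)=C\C=O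
F5 | step 9 | (5S)-5-[(2E,6E)-6-{[(tert-butyldimethylsilyl)oxy]methyl}-8-hydroxy-2-methylocta-2,6-dien-1-yl]-3-[(4,4,5,5-tetramethyl-1,3,2-dioxaborolan-2-yl)methyl]furan-2(5H)-one | O=C1O[C@@H](C/C(C)=C/CC/C(CO[Si](C)(C)C(C)(C)C)=C\CO)C=C1CB1OC(C)(C)C(C)(C)O1
F6 | step 9 | (2E,6E)-3-{[(tert-butyldimethylsilyl)oxy]methyl}-7-methyl-8-{(2S)-5-oxo-4-[(4,4,5,5-tetramethyl-1,3,2-dioxaborolan-2-yl)methyl]-2,5-dihydrofuran-2-yl}octa-2,6-dienal | O=C1O[C@@H](C/C(C)=C/CC/C(CO[Si](C)(C)C(C)(C)C)=C\C=O)C=C1CB1OC(C)(C)C(C)(C)O1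
F7 | step 14 | (2Z)-2-{[(tert-butyldimethylsilyl)oxy]methyl}but-2-enoic 2,4,6-trichlorobenzoic anhydride | C/C=C(/CO[Si](C)(C)C(C)(C)C)C(=O)OC(=O)c1c(Cl)cc(Cl)cc1Cl
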